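## Structural features

The target is a diaryl ether of two benzoic acids and has no stereocentre. Ring A is pentasubstituted (a1 OCH3, a2 H, a3 CO2H, a4 ether oxygen, a5 OH, a6 Cl), so chlorine sits between two oxygens and three neighbouring oxygens (a1, a5, a4) must be told apart as methyl ether, free phenol and aryl ether. Ring B carries b1 CO2H, b2 ether oxygen, b3 H, b4 CH3, b5 H and b6 OH. The ether oxygen joins a4 to b2 and is flanked by a carboxyl on each ring and by the a5 hydroxyl, which makes arylation of a phenol (Ullmann or SNAr type) an unattractive way to form it. Fragile points are the a6 chlorine (hydrogenolysis), the electron-rich phenol rings (chlorination or over-oxidation when an oxidant is used late), the 2,6-dioxygenated benzoic acid of ring B (decarboxylation in hot acid) and the need to unmask a5 without touching the a1 methyl ether. The difficulty is regiochemical: six defined positions on ring A, the 1,2,3,5 pattern on ring B and the crowded C–O–C link. The key step uses the fact that b6–OH and b1–CO2H are neighbours: b6–OH is the oxidation product of a b6–B bond and b1–CO2H that of a b1–CH2O group, and both fit into one five-membered cyclic boronate. Ring B can then be cut into three alkyne units (b6–b5, b1–b2, b3–b4), with the ether oxygen already bonded to the alkyne carbon b2.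

## Logic of the disconnections

**26 back to 25.** The O–CH2Ph bond at a5 is cut. The a5 phenol must stay distinct from the a1 methyl ether and the a4 oxygen from the third step on, and a benzyl ether survives base, organolithium, peroxide, MnO2 and chlorite. The skeleton is not simplified, but every later step can ignore a5. The forward cleavage must spare a6–Cl (which excludes hydrogenolysis), the a1 methyl ether and the diaryl ether, so a boron Lewis acid with a cation scavenger at low temperature is required.

**25 back to 24 and 23.** The C–O bonds of both carboxyl groups are taken back to the two aldehydes of 24, and the ring B aldehyde further to the benzylic alcohol of 23. The ring-forming step delivers the b1 carbon as CH2–O, and a carboxyl or ester on ring A would not survive the organolithium step. Both acids then arise in one flask, and ring A needs no redox change before 24. The MnO2 oxidation must stop at the aldehyde and spare the phenol, and the chlorite oxidation needs a hypochlorite scavenger because ring B carries a free phenol.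

**23 back to 21 (through 22).** The b6–O bond is traced to a b6–B bond and the a3 aldehyde to its dimethyl acetal. Boron marks b6 unambiguously, and the acetal is the form in which the a3 carbon tolerates organolithium and alkaline peroxide. The oxaborole of 21 holds the future phenol and the future carboxyl carbon of ring B in one masked unit. Peroxide must be destroyed before acid unveils the ring A aldehyde, and the acid must be mild enough for the new hydroxybenzyl alcohol.

**21 back to 14, 18 and 19 (through 20).** Bonds b6–b1, b2–b3 and b4–b5 are cut, together with the B–O bond of the tether. Ring B falls into three alkynes, and the crowded a4–O–b2 link is already present in 14 as an O–C(sp) bond, so no diaryl ether coupling is needed. Six ring carbons with four substituents in the correct order come from three small pieces in one operation. The forward step must choose one of many possible trimers: the tether has to pair 14 with 18, and the third alkyne has to insert in one orientation.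

**18 back to 15 and 16 (through 17).** The B–C(sp) bond is cut. An alkynylboronate with exchangeable alkoxy groups is needed for the tether and is best made fresh from two catalogue reagents. The ate complex must be cleaved with anhydrous acid, because water would hydrolyse the product.

**14 back to 11 (through 12 and 13), 11 to 10, and 10 to 8 and 9.** The C(sp)–CH2OH bond is cut (acetylide plus a one-carbon electrophile), the triple bond is traced to a 1,2-dichlorovinyl ether, the acetal to the aldehyde, and the O–C(vinyl) bond to the phenol 8 and the C2 unit 9. Addition of a phenoxide to an in-situ chloroalkyne is little affected by the two ortho substituents that would block an arylation. Ring A is reduced to a simple salicylaldehyde. The aldehyde must be masked before the organolithium step, and the acid-sensitive alkynyl ether 14 must be handled under neutral or basic conditions.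

**8 back to 7, and 7 back to 5 (through 6).** The a3–CHO bond is cut (ortho-formylation directed by the a4 phenol), then the a4–O bond is traced to an a4–CHO bond (aryl migration to oxygen). The a4 oxygen and the a3 carbon are thus introduced one after the other through the same kind of handle, and ring A becomes a trisubstituted benzaldehyde. The formylation must go ortho to the free hydroxyl only, which a magnesium phenoxide secures, since the alternative site a2 is activated by the two ether oxygens.

**5 back to 4, 3 and 1 (through 2).** The O–CH2Ph and O–CH3 bonds and the first a4–CHO bond are cut. The symmetric diol 1 already has chlorine between two oxygens, so its position is never in doubt. The symmetry is broken by one formylation, after which the two hydroxyls differ in acidity (para against ortho to the formyl group, the latter hydrogen-bonded). The methylation must be run with a base that deprotonates only the para hydroxyl.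

## Other disconnections considered

**Alternative 1:** anodic coupling closing ring A.
- Cut: the a3–a4 bond of ring A at the oxidation level of a cyclohexenone, so ring A is built last and ring B is present from the start as a benzoate.
- Forward key step: the open-chain keto ester A1 would be silylated in situ (lithium amide base, chlorosilane) to a ketene silyl acetal at a3 and a 2-silyloxydiene ending at a4. Oxidation at a carbon anode would join these two electron-rich termini and give the trans-disubstituted 3-methoxycyclohexenone A2.
- In favour: both carboxyl carbons are esters from the outset, so no late oxidation of alcohols to acids is needed; on this point it is better than the chosen plan. The ether oxygen is attached by simple alkylation of a phenol. The umpolung coupling needs no leaving group at a3 or a4.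
- Against: ring A emerges non-aromatic and without chlorine. The two stereocentres formed are destroyed on dehydrogenation. Chlorine must then be placed at a6 in competition with a2 (para to the new hydroxyl) and with the electron-rich ring B. The base must also choose among three acidic sites (a3, a4 and the vinylogous a2 position), and the anode must oxidise an enol ether in preference to the alkoxy-substituted arene.
- Comparison: structurally the chosen plan is safer because a6–Cl comes from a starting material. Mechanistically both key steps are untested on their substrate class, so they are equal there. In step economy Alternative 1 saves the two alcohol-to-acid oxidations but adds aromatization, chlorination and hydrolysis of two esters (one di-ortho-substituted), so no net saving is expected.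

**Alternative 2:** ring B from an aryloxypyrone ester and a ketene acetal.
- Cut: bonds b4–b5 and b6–b1.
- Forward key step: the 4-aryloxy-6-methyl-2-pyrone-3-carboxylate A3 and 1,1-dimethoxyethene A4 would combine on heating in an inverse-demand Diels–Alder reaction across C6 and C3 of the pyrone. Loss of CO2 and methanol from the bridged adduct would give the 2-methoxybenzoate A5.
- In favour: the reaction class is well established for 3-alkoxycarbonyl-2-pyrones, and its regiochemistry follows from polarization (the nucleophilic CH2 of A4 bonds to C6). No organolithium, boron or ruthenium chemistry is needed, and both carboxyl carbons are at their final oxidation level. On precedent for the ring-forming step and on oxidation-state economy it is better than the chosen plan.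
- Against: the aryloxy group at C4 is a donor that lowers the electrophilicity of the pyrone, and the methyl group makes C6 fully substituted, so forcing conditions are likely. A4 could instead attack C4 and expel the ring A aryloxide. The b6 oxygen arrives as a methyl ether that must be cleaved next to the a1 methyl ether (plausible by chelation to the ortho ester, but a second selectivity problem). The di-ortho-substituted ring B ester is slow to hydrolyse. The a4–O bond to the pyrone must be made with a hindered ortho-carboxylated phenoxide.
- Comparison: structurally the chosen plan forms the crowded ether as an O–C(sp) bond and ends with a single benzyl ether cleavage, which is cleaner. Mechanistically Alternative 2 stands on firmer ground. The step count is expected to be about equal.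

**Alternative 3:** ring B by Danheiser benzannulation.
- Cut: bonds b6–b1, b2–b3 and b5–b6.
- Forward key step: the silylated aryl alkynyl ether A6 and 3-methylcyclobutenone A7 would be heated. A7 opens to a vinylketene, which undergoes (2+2) cycloaddition with the electron-rich alkyne (ketene carbonyl carbon to b1). A 4π opening and 6π electrocyclization followed by tautomerization would give the phenol A8.
- In favour: the b6 phenol is delivered directly, with no boron to oxidise. Only two components are involved and no metal. The regiochemistry follows from the polarization of the alkynyl ether. On these points it is the equal or the better of the chosen plan, and it uses the same ring A chemistry up to the alkynyl ether (A6 is the bis-silyl relative of 14), so it is equal there too.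
- Against: A7 is not a catalogue compound, is volatile and labile, and needs several steps of its own. The cascade needs prolonged heating of an acid- and heat-sensitive aryl alkynyl ether. An aryloxy alkyne is a weaker ketenophile than an alkoxy or siloxy alkyne, so vinylketene dimerization may compete. The phenol formed can be acylated by excess vinylketene.
- Comparison: structurally both plans give the same ring B pattern with b1 at the alcohol level, and A8 then needs the same desilylation, MnO2, chlorite and debenzylation sequence, so the end game is equal. Mechanistically Alternative 3 relies on a closer precedent for heteroatom-substituted alkynes, whereas the chosen plan runs at room temperature and takes its C2 and C3 units from catalogue reagents. Once the preparation of A7 is counted, no saving in steps is expected.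

Key step: step 10

Remark on the chemistry: the substitution patterns of 14 and 21 were checked position by position against 26 and need no change in connectivity; the a3 carbon is carried through the key step as a dimethyl acetal (aldehyde level) and not as a protected hydroxymethyl group, which alters only a spectator group and saves a reduction, a silylation and a separate deprotection; the conversion of 5 into 7 is a Baeyer–Villiger reaction, since an O-alkylated benzaldehyde does not undergo the classical Dakin reaction; there is no stereocentre, and the (E) double bond of 10 and 11 disappears in step 8.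

## Route

Step 1
Reactants: 1 2-chlororesorcinol (2-chlorobenzene-1,3-diol)
Product: 3 3-chloro-2,4-dihydroxybenzaldehyde, via iminium chloride 2 (not isolated)
Conditions: POCl3, DMF, MeCN, −15 °C to rt; then H2O, 50 °C
Reagents that add atoms: N,N-dimethylformamide, CN(C)C=O; water, O
Why: Vilsmeier–Haack formylation; the two free positions ortho to one hydroxyl and para to the other are equivalent, and the first formyl group deactivates the ring against a second attack.

Step 2
Reactants: 3 3-chloro-2,4-dihydroxybenzaldehyde
Product: 4 3-chloro-2-hydroxy-4-methoxybenzaldehyde
Conditions: MeI (1.1 equiv), KHCO3, DMF, rt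
Reagents that add atoms: iodomethane, CI
Why: Williamson etherification; the hydroxyl para to the formyl group is the more acidic and is not hydrogen-bonded, so hydrogen carbonate should deprotonate and methylate only this one.

Step 3
Reactants: 4 3-chloro-2-hydroxy-4-methoxybenzaldehyde
Product: 5 2-(benzyloxy)-3-chloro-4-methoxybenzaldehyde
Conditions: BnBr, K2CO3, DMF, 60 °C
Reagents that add atoms: benzyl bromide, BrCc1ccccc1
Why: Williamson etherification of the remaining chelated hydroxyl with a stronger base and heat; benzyl is chosen because BCl3 can remove it at the end without hydrogenolysis of the aryl chloride.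

Step 4
Reactants: 5 2-(benzyloxy)-3-chloro-4-methoxybenzaldehyde
Product: 7 2-(benzyloxy)-3-chloro-4-methoxyphenol, via aryl formate 6 (not isolated)
Conditions: mCPBA, CH2Cl2, 0 °C to rt; then K2CO3 (cat.), MeOH, rt
Reagents that add atoms: 3-chloroperoxybenzoic acid, OOC(=O)c1cccc(Cl)c1
Why: Baeyer–Villiger oxidation; the aryl group, made electron-rich by the ortho benzyloxy and para methoxy groups, should migrate in preference to hydride, and the formate is cleaved by methanolysis.

Step 5
Reactants: 7 2-(benzyloxy)-3-chloro-4-methoxyphenol
Product: 8 3-(benzyloxy)-4-chloro-2-hydroxy-5-methoxybenzaldehyde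
Conditions: MgCl2, Et3N, (CH2O)n, MeCN, reflux; then 1 M HCl
Reagents that add atoms: formaldehyde (as paraformaldehyde), C=O
Why: Casnati–Skattebøl ortho-formylation; the magnesium phenoxide delivers formaldehyde to the only free ortho position (a3) and not to a2, and a second equivalent of formaldehyde takes up hydride to give the aldehyde.

Step 6
Reactants: 8 3-(benzyloxy)-4-chloro-2-hydroxy-5-methoxybenzaldehyde, 9 trichloroethylene
Product: 10 3-(benzyloxy)-4-chloro-2-{[(E)-1,2-dichloroethenyl]oxy}-5-methoxybenzaldehyde
Conditions: K2CO3, DMF, 70 °C
Reagents that add atoms: none
Why: Elimination–addition; base converts 9 into dichloroethyne, to which the phenoxide adds with anti protonation to give the (E)-dichlorovinyl ether. The small linear electrophile should tolerate the two ortho substituents that would hinder an arylation.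

Step 7
Reactants: 10 3-(benzyloxy)-4-chloro-2-{[(E)-1,2-dichloroethenyl]oxy}-5-methoxybenzaldehyde
Product: 11 2-(benzyloxy)-3-chloro-1-{[(E)-1,2-dichloroethenyl]oxy}-6-(dimethoxymethyl)-4-methoxybenzene
Conditions: HC(OMe)3, MeOH, TsOH (cat.), rt; then Et3N
Reagents that add atoms: trimethyl orthoformate, COC(OC)OC; methanol, CO
Why: Acid-catalysed acetalization with the orthoformate as water scavenger; the electron-poor dichlorovinyl ether should not be protonated under these conditions, and the acetal masks the aldehyde against n-BuLi.

Step 8
Reactants: 11 2-(benzyloxy)-3-chloro-1-{[(E)-1,2-dichloroethenyl]oxy}-6-(dimethoxymethyl)-4-methoxybenzene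
Product: 14 3-[2-(benzyloxy)-3-chloro-6-(dimethoxymethyl)-4-methoxyphenoxy]prop-2-yn-1-ol, via chloroalkynyl ether 12 (not isolated), via lithium acetylide 13 (not isolated)
Conditions: n-BuLi (2.3 equiv), THF, −78 °C; then (CH2O)n, −78 °C to rt; H2O quench; chromatography on Et3N-deactivated silica
Reagents that add atoms: formaldehyde (as paraformaldehyde), C=O
Why: Dehydrochlorination to the chloroalkyne, chlorine–lithium exchange to the lithium aryloxyacetylide and 1,2-addition to formaldehyde, the standard route from dichlorovinyl ethers to alkynyl ethers. At −78 °C the aryl chloride, the acetal and the benzyl ether should not react.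

Step 9
Reactants: 15 ethynylmagnesium bromide, 16 triisopropyl borate
Product: 18 diisopropyl ethynylboronate, via borate complex 17 (not isolated)
Conditions: THF, −78 °C; then HCl in Et2O, −78 °C to rt; filtration, distillation
Reagents that add atoms: none
Why: Addition of the alkynyl Grignard reagent to the borate gives a stable ate complex at low temperature, which prevents double addition; anhydrous HCl then removes one isopropoxide and releases the alkynylboronic ester.

Step 10
Reactants: 14 3-[2-(benzyloxy)-3-chloro-6-(dimethoxymethyl)-4-methoxyphenoxy]prop-2-yn-1-ol, 18 diisopropyl ethynylboronate, 19 propyne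
Product: 21 4-[2-(benzyloxy)-3-chloro-6-(dimethoxymethyl)-4-methoxyphenoxy]-6-methyl-1-(propan-2-yloxy)-1,3-dihydro-2,1-benzoxaborole, via tethered diyne 20 (not isolated)
Conditions: [Ru(C5Me5)Cl(C8H12)] (10 mol %), propyne (1 atm, excess), ClCH2CH2Cl, rt; 14 and 18 (1.2 equiv) added slowly; filtration, evaporation, used crude
Reagents that add atoms: none
Why: Proposed new method: the propargylic hydroxyl of 14 exchanges with one isopropoxy group of 18 to give the B–O-tethered 1,6-diyne 20, whose two alkynes bind the Ru(C5Me5)Cl fragment (divalent ruthenium) and undergo oxidative cyclization to a ruthenacyclopentadiene fused to the five-membered oxaborole, which forms bond b6–b1; propyne then adds at the unsubstituted Ru–C(b5) end with its methyl-bearing carbon, and reductive elimination joins its CH carbon to the aryloxy-bearing carbon, forming b4–b5 and b2–b3 and releasing 21. The closest known reaction type is the ruthenium-catalysed cyclotrimerization of an alkynylboronate, a propargylic alcohol and a terminal alkyne through the same temporary boronate tether, supported by transition-metal-catalysed (2+2+2) cycloadditions of ynamides and alkynyl ethers; the new element is an aryl alkynyl ether as the tethered alkyne. Ring B is closed by a metal-templated (2+2+2) cycloaddition in which two components are joined through the tether and the third enters intermolecularly, while the oxaborole is closed beforehand by B–O exchange and becomes ring-fused in the oxidative cyclization; no stereocentre is formed. Chemoselectivity among the three alkynes rests on the tether, which makes the union of 14 and 18 intramolecular, and on slow addition into excess propyne, which keeps the diyne from serving as its own third partner. Regioselectivity rests on the two ends of the ruthenacycle: b2 carries the bulky 2,6-disubstituted aryloxy group and is a donor-stabilised, less reactive terminus, whereas b5 carries only hydrogen, so the methyl group should end at b4, meta to both boron and the aryloxy group. The conditions are neutral and at room temperature, which the acetal, the benzyl ether, the aryl chloride and the acid-sensitive alkynyl ether should tolerate.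

Step 11
Reactants: 21 4-[2-(benzyloxy)-3-chloro-6-(dimethoxymethyl)-4-methoxyphenoxy]-6-methyl-1-(propan-2-yloxy)-1,3-dihydro-2,1-benzoxaborole
Product: 23 3-(benzyloxy)-4-chloro-2-[3-hydroxy-2-(hydroxymethyl)-5-methylphenoxy]-5-methoxybenzaldehyde, via acetal diol 22 (not isolated)
Conditions: H2O2 (30%), NaOH, THF/H2O, 0 °C to rt; Na2S2O3; then 1 M HCl, THF, rt
Reagents that add atoms: hydrogen peroxide, OO; water, O
Why: Oxidation of the aryl C–B bond by hydroperoxide (1,2-shift of the aryl group from boron to oxygen) frees the b6 phenol and the b1 hydroxymethyl group from the borate. The acetal is hydrolysed only after the peroxide is reduced, so the ring A aldehyde never meets alkaline peroxide.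

Step 12
Reactants: 23 3-(benzyloxy)-4-chloro-2-[3-hydroxy-2-(hydroxymethyl)-5-methylphenoxy]-5-methoxybenzaldehyde
Product: 24 3-(benzyloxy)-4-chloro-2-(2-formyl-3-hydroxy-5-methylphenoxy)-5-methoxybenzaldehyde
Conditions: MnO2 (activated, excess), CH2Cl2, rt
Reagents that add atoms: none
Why: Selective oxidation of a benzylic alcohol by manganese dioxide, which should stop at the aldehyde; the product is a hydrogen-bonded salicylaldehyde, and the phenol, the aryl ethers and the existing aldehyde are not expected to react.

Step 13
Reactants: 24 3-(benzyloxy)-4-chloro-2-(2-formyl-3-hydroxy-5-methylphenoxy)-5-methoxybenzaldehyde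
Product: 25 3-(benzyloxy)-2-(2-carboxy-3-hydroxy-5-methylphenoxy)-4-chloro-5-methoxybenzoic acid
Conditions: NaClO2, NaH2PO4, 2-methylbut-2-ene (large excess), t-BuOH/THF/H2O, 0 °C to rt
Reagents that add atoms: sodium chlorite, [Na+].[O-]Cl=O
Why: Pinnick oxidation of both aldehydes by chlorous acid; the alkene traps hypochlorous acid so that the phenolic ring B is not chlorinated, and the mild buffered conditions suit phenolic aldehydes.

Step 14
Reactants: 25 3-(benzyloxy)-2-(2-carboxy-3-hydroxy-5-methylphenoxy)-4-chloro-5-methoxybenzoic acid
Product: 26 2-(2-carboxy-3-hydroxy-5-methylphenoxy)-4-chloro-3-hydroxy-5-methoxybenzoic acid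
Conditions: BCl3 (excess), C6HMe5, CH2Cl2, −78 to 0 °C; then MeOH, H2O
Reagents that add atoms: none
Why: Lewis-acid cleavage of the benzyl ether with pentamethylbenzene as benzyl cation scavenger, which keeps ring B from being benzylated. The a1 methyl ether has no neighbouring carbonyl to assist its cleavage and should survive, and the aryl chloride is not at risk as it would be under hydrogenolysis.

## Compound list

1 | 2-chlororesorcinol (2-chlorobenzene-1,3-diol) | Oc1cccc(O)c1Cl | starting material
2 | [(3-chloro-2,4-dihydroxyphenyl)methylidene]dimethylammonium chloride | C[N+](C)=Cc1ccc(O)c(Cl)c1O.[Cl-] | intermediate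
3 | 3-chloro-2,4-dihydroxybenzaldehyde | O=Cc1ccc(O)c(Cl)c1O | intermediate
4 | 3-chloro-2-hydroxy-4-methoxybenzaldehyde | COc1ccc(C=O)c(O)c1Cl | intermediate
5 | 2-(benzyloxy)-3-chloro-4-methoxybenzaldehyde | COc1ccc(C=O)c(OCc2ccccc2)c1Cl | intermediate
6 | 2-(benzyloxy)-3-chloro-4-methoxyphenyl formate | COc1ccc(OC=O)c(OCc2ccccc2)c1Cl | intermediate
7 | 2-(benzyloxy)-3-chloro-4-methoxyphenol | COc1ccc(O)c(OCc2ccccc2)c1Cl | intermediate
8 | 3-(benzyloxy)-4-chloro-2-hydroxy-5-methoxybenzaldehyde | COc1cc(C=O)c(O)c(OCc2ccccc2)c1Cl | intermediate
9 | trichloroethylene | ClC=C(Cl)Cl | starting material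
10 | 3-(benzyloxy)-4-chloro-2-{[(E)-1,2-dichloroethenyl]oxy}-5-methoxybenzaldehyde | COc1cc(C=O)c(O/C(Cl)=C\Cl)c(OCc2ccccc2)c1Cl | intermediate
11 | 2-(benzyloxy)-3-chloro-1-{[(E)-1,2-dichloroethenyl]oxy}-6-(dimethoxymethyl)-4-methoxybenzene | COc1cc(C(OC)OC)c(O/C(Cl)=C\Cl)c(OCc2ccccc2)c1Cl | intermediate
12 | 2-(benzyloxy)-3-chloro-1-[(chloroethynyl)oxy]-6-(dimethoxymethyl)-4-methoxybenzene | COc1cc(C(OC)OC)c(OC#CCl)c(OCc2ccccc2)c1Cl | intermediate
13 | {[2-(benzyloxy)-3-chloro-6-(dimethoxymethyl)-4-methoxyphenoxy]ethynyl}lithium | COc1cc(C(OC)OC)c(OC#C[Li])c(OCc2ccccc2)c1Cl | intermediate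
14 | 3-[2-(benzyloxy)-3-chloro-6-(dimethoxymethyl)-4-methoxyphenoxy]prop-2-yn-1-ol | COc1cc(C(OC)OC)c(OC#CCO)c(OCc2ccccc2)c1Cl | intermediate
15 | ethynylmagnesium bromide | C#C[Mg]Br | starting material
16 | triisopropyl borate | CC(C)OB(OC(C)C)OC(C)C | starting material
17 | bromomagnesium ethynyltri(propan-2-yloxy)borate | C#C[B-](OC(C)C)(OC(C)C)OC(C)C.[Mg+2].[Br-] | intermediate
18 | diisopropyl ethynylboronate | C#CB(OC(C)C)OC(C)C | intermediate
19 | propyne | CC#C | starting material
20 | propan-2-yl 3-[2-(benzyloxy)-3-chloro-6-(dimethoxymethyl)-4-methoxyphenoxy]prop-2-yn-1-yl ethynylboronate | COc1cc(C(OC)OC)c(OC#CCOB(C#C)OC(C)C)c(OCc2ccccc2)c1Cl | intermediate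
21 | 4-[2-(benzyloxy)-3-chloro-6-(dimethoxymethyl)-4-methoxyphenoxy]-6-methyl-1-(propan-2-yloxy)-1,3-dihydro-2,1-benzoxaborole | CC(C)OB1OCc2c1cc(C)cc2Oc1c(C(OC)OC)cc(OC)c(Cl)c1OCc1ccccc1 | intermediate
22 | 3-[2-(benzyloxy)-3-chloro-6-(dimethoxymethyl)-4-methoxyphenoxy]-2-(hydroxymethyl)-5-methylphenol | COc1cc(C(OC)OC)c(Oc2cc(C)cc(O)c2CO)c(OCc2ccccc2)c1Cl | intermediate
23 | 3-(benzyloxy)-4-chloro-2-[3-hydroxy-2-(hydroxymethyl)-5-methylphenoxy]-5-methoxybenzaldehyde | COc1cc(C=O)c(Oc2cc(C)cc(O)c2CO)c(OCc2ccccc2)c1Cl | intermediate
24 | 3-(benzyloxy)-4-chloro-2-(2-formyl-3-hydroxy-5-methylphenoxy)-5-methoxybenzaldehyde | COc1cc(C=O)c(Oc2cc(C)cc(O)c2C=O)c(OCc2ccccc2)c1Cl | intermediate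
25 | 3-(benzyloxy)-2-(2-carboxy-3-hydroxy-5-methylphenoxy)-4-chloro-5-methoxybenzoic acid | COc1cc(C(=O)O)c(Oc2cc(C)cc(O)c2C(=O)O)c(OCc2ccccc2)c1Cl | intermediate
26 | 2-(2-carboxy-3-hydroxy-5-methylphenoxy)-4-chloro-3-hydroxy-5-methoxybenzoic acid | COc1cc(C(=O)O)c(Oc2cc(C)cc(O)c2C(=O)O)c(O)c1Cl | target

## Step count and least certain steps

Total: 14 steps. Longest linear sequence: 13 steps (steps 1 to 8 and 10 to 14); step 9 is a one-step branch.

**Step 10 (key step, bears the label "Proposed new method:").**
- What may go wrong: failure of the oxidative cyclization because the hindered, donor-substituted alkynyl ether binds ruthenium unproductively; homotrimerization of propyne or of 18 outrunning the tethered pathway; insertion of propyne in the reverse orientation; loss of the tether by hydrolysis; acid-induced hydration or acetal-assisted cyclization of the alkynyl ether.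
- Fallback (known chemistry): ring B is taken ready-made and the ether formed by nucleophilic aromatic substitution next to a formyl group. It sets out from 8 and returns to the route at 26. Purchased 2,6-difluoro-4-methylbenzaldehyde (Cc1cc(F)c(C=O)c(F)c1) and benzyl alcohol (K2CO3, DMF) would give 2-(benzyloxy)-6-fluoro-4-methylbenzaldehyde F1. The phenoxide of 8 (Cs2CO3, DMF, 100 °C) would displace the remaining fluoride, activated by the ortho formyl group, to give 3-(benzyloxy)-2-[3-(benzyloxy)-2-formyl-5-methylphenoxy]-4-chloro-5-methoxybenzaldehyde F2. Pinnick oxidation would give 3-(benzyloxy)-2-[3-(benzyloxy)-2-carboxy-5-methylphenoxy]-4-chloro-5-methoxybenzoic acid F3, and BCl3 with C6HMe5 would remove both benzyl groups to give 26.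

**Step 8.**
- What may go wrong: slow, heterogeneous capture of the lithium acetylide by paraformaldehyde with decomposition on warming; competing lithiation of the arene; acid-induced hydration or rearrangement of the aryloxypropynol during isolation.
- Fallback: the one-carbon unit is introduced by acylation and reduction. It sets out from 11 and returns at 14. The acetylide generated as in step 8 would be trapped at −78 °C with methyl chloroformate to give the push–pull alkyne methyl 3-[2-(benzyloxy)-3-chloro-6-(dimethoxymethyl)-4-methoxyphenoxy]prop-2-ynoate F4, which is more robust and can be stored. Reduction with i-Bu2AlH (CH2Cl2, −78 °C) shortly before the key step would give 14.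

**Step 6.**
- What may go wrong: poor addition of the hydrogen-bonded, doubly ortho-substituted formylphenoxide to dichloroethyne, and base-induced degradation of the aldehyde in hot DMF.
- Fallback: a redox detour that removes the hydrogen bond and raises the nucleophilicity of the phenoxide. It sets out from 8 and returns at 10. NaBH4 (MeOH, 0 °C) would give 2-(benzyloxy)-3-chloro-6-(hydroxymethyl)-4-methoxyphenol F5. K2CO3 and 9 in DMF would etherify only the phenoxide to give [3-(benzyloxy)-4-chloro-2-{[(E)-1,2-dichloroethenyl]oxy}-5-methoxyphenyl]methanol F6. MnO2 would then give 10.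

**Step 13.**
- What may go wrong: electrophilic chlorination of the phenolic ring B by hypochlorous acid despite the scavenger, and sluggish oxidation of the hydrogen-bonded, doubly ortho-substituted aldehyde.
- Fallback: the phenol is masked during the oxidation. It sets out from 24 and returns at 25. Ac2O and pyridine would give 3-[2-(benzyloxy)-3-chloro-6-formyl-4-methoxyphenoxy]-2-formyl-5-methylphenyl acetate F7. Pinnick oxidation would give 2-[3-(acetyloxy)-2-carboxy-5-methylphenoxy]-3-(benzyloxy)-4-chloro-5-methoxybenzoic acid F8. K2CO3 in MeOH/H2O would remove the acetate to give 25.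

## Further compounds

F1 | step 10 | 2-(benzyloxy)-6-fluoro-4-methylbenzaldehyde | Cc1cc(F)c(C=O)c(OCc2ccccc2)c1
F2 | step 10 | 3-(benzyloxy)-2-[3-(benzyloxy)-2-formyl-5-methylphenoxy]-4-chloro-5-methoxybenzaldehyde | COc1cc(C=O)c(Oc2cc(C)cc(OCc3ccccc3)c2C=O)c(OCc2ccccc2)c1Cl
F3 | step 10 | 3-(benzyloxy)-2-[3-(benzyloxy)-2-carboxy-5-methylphenoxy]-4-chloro-5-methoxybenzoic acid | COc1cc(C(=O)O)c(Oc2cc(C)cc(OCc3ccccc3)c2C(=O)O)c(OCc2ccccc2)c1Cl
F4 | step 8 | methyl 3-[2-(benzyloxy)-3-chloro-6-(dimethoxymethyl)-4-methoxyphenoxy]prop-2-ynoate | COC(=O)C#COc1c(C(OC)OC)cc(OC)c(Cl)c1OCc1ccccc1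
F5 | step 6 | 2-(benzyloxy)-3-chloro-6-(hydroxymethyl)-4-methoxyphenol | COc1cc(CO)c(O)c(OCc2ccccc2)c1Cl
F6 | step 6 | [3-(benzyloxy)-4-chloro-2-{[(E)-1,2-dichloroethenyl]oxy}-5-methoxyphenyl]methanol | COc1cc(CO)c(O/C(Cl)=C\Cl)c(OCc2ccccc2)c1Cl
F7 | step 13 | 3-[2-(benzyloxy)-3-chloro-6-formyl-4-methoxyphenoxy]-2-formyl-5-methylphenyl acetate | COc1cc(C=O)c(Oc2cc(C)cc(OC(C)=O)c2C=O)c(OCc2ccccc2)c1Cl
F8 | step 13 | 2-[3-(acetyloxy)-2-carboxy-5-methylphenoxy]-3-(benzyloxy)-4-chloro-5-methoxybenzoic acid | COc1cc(C(=O)O)c(Oc2cc(C)cc(OC(C)=O)c2C(=O)O)c(OCc2ccccc2)c1Cl
A1 | alternative 1 | methyl 2-(benzyloxy)-6-{[(3E)-4,7-dimethoxy-2,7-dioxohept-3-en-1-yl]oxy}-4-methylbenzoate | COC(=O)CC/C(OC)=C\C(=O)COc1cc(C)cc(OCc2ccccc2)c1C(=O)OC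
A2 | alternative 1 | methyl 2-(benzyloxy)-6-{[trans-4-methoxy-6-(methoxycarbonyl)-2-oxocyclohex-3-en-1-yl]oxy}-4-methylbenzoate (racemic, one enantiomer drawn) | COC1=CC(=O)[C@H](Oc2cc(C)cc(OCc3ccccc3)c2C(=O)OC)[C@@H](C(=O)OC)C1
A3 | alternative 2 | methyl 4-[2-(benzyloxy)-3-chloro-4-methoxy-6-(methoxycarbonyl)phenoxy]-6-methyl-2-oxo-2H-pyran-3-carboxylate | COC(=O)c1c(Oc2c(C(=O)OC)cc(OC)c(Cl)c2OCc2ccccc2)cc(C)oc1=O
A4 | alternative 2 | 1,1-dimethoxyethene | C=C(OC)OC
A5 | alternative 2 | methyl 3-(benzyloxy)-4-chloro-5-methoxy-2-[3-methoxy-2-(methoxycarbonyl)-5-methylphenoxy]benzoate | COC(=O)c1c(OC)cc(C)cc1Oc1c(C(=O)OC)cc(OC)c(Cl)c1OCc1ccccc1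
A6 | alternative 3 | tert-butyl({3-[2-(benzyloxy)-6-({[tert-butyl(dimethyl)silyl]oxy}methyl)-3-chloro-4-methoxyphenoxy]prop-2-yn-1-yl}oxy)dimethylsilane | COc1cc(CO[Si](C)(C)C(C)(C)C)c(OC#CCO[Si](C)(C)C(C)(C)C)c(OCc2ccccc2)c1Cl
A7 | alternative 3 | 3-methylcyclobut-2-en-1-one | CC1=CC(=O)C1
A8 | alternative 3 | 3-[2-(benzyloxy)-6-({[tert-butyl(dimethyl)silyl]oxy}methyl)-3-chloro-4-methoxyphenoxy]-2-({[tert-butyl(dimethyl)silyl]oxy}methyl)-5-methylphenol | COc1cc(CO[Si](C)(C)C(C)(C)C)c(Oc2cc(C)cc(O)c2CO[Si](C)(C)C(C)(C)C)c(OCc2ccccc2)c1Cl
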